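## Retrosynthetic overview
1. The cross-conjugated dienone is cut on both sides of its C=O. This gives a ring-bound 2-iodoalkene, CO and an (E)-alkenylstannane (carbonylative Stille coupling, last step).
2. The C3–O bond of the tiglate comes from SN2 attack of caesium tiglate on an axial α-chloro ketone, with inversion.
3. The cyclohexanone comes from an epoxycyclopentyl dichloromethyl carbinol. The ring carbon that bears the side chain shifts 1,2 onto CHCl2 (one-carbon ring expansion). The carbinol OH first steers the epoxidation and then becomes the C2 ketone.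
4. The carbinol comes from LiCHCl2 and an (R)-5-alkenyl-2-methylcyclopentenone. The C–C(sp2) bond and stereocentre of that enone come from an enantioconvergent nickel coupling of the racemic 5-bromo enone with an α-silylvinylzinc.
5. Ring order: cyclopentene (bought), then oxirane (made on the five-membered ring), then cyclohexanone (by expansion). Locants C1–C6 follow the 7-oxabicyclo[4.1.0]heptane name of the target.

Assumption: the sense of induction of the nickel/ligand pair in step 2 cannot be predicted, so the ligand antipode that gives the (R)-ketone is used.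

## Route

Step 1
Reactants: 1 2-methylcyclopent-2-en-1-one
Product: 4 rac-5-bromo-2-methylcyclopent-2-en-1-one, via lithium dienolate 2 (not isolated), via silyl dienol ether 3 (not isolated)
Conditions: LiN(SiMe3)2, THF, −78 °C; Me3SiCl; then NBS, −78 to −40 °C
Reagents that add atoms: N-bromosuccinimide, O=C1CCC(=O)N1Br
Why: Kinetic α′-deprotonation gives the cross-conjugated dienolate, and its silyl ether is brominated at C5 (electrophilic α-halogenation of a silyl enol ether); the new centre is deliberately racemic because step 2 erases it.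

Step 2
Reactants: 4 rac-5-bromo-2-methylcyclopent-2-en-1-one; 5 (1-bromoethenyl)trimethylsilane
Product: 8 (5R)-2-methyl-5-[1-(trimethylsilyl)ethenyl]cyclopent-2-en-1-one, via Grignard reagent 6 (not isolated), via alkenylzinc chloride 7 (not isolated)
Conditions: 5, Mg, THF, 40 °C; ZnCl2, 0 °C; then 4, NiCl2(MeOCH2CH2OMe) (10 mol %), Ph-pybox [2,6-bis(4-phenyl-4,5-dihydro-1,3-oxazol-2-yl)pyridine] (13 mol %) of the handedness that gives 8, MeOCH2CH2OMe/THF, −20 °C
Reagents that add atoms: none
Why: Proposed new method: monovalent nickel abstracts bromine from either enantiomer of 4 to give one planar α-keto radical, the ligand-bound alkenylnickel (divalent) captures it, and reductive elimination from trivalent nickel forms the C5–C(sp2) bond and sets (R) under ligand control, base-free at −20 °C so that the tertiary α-centre neither racemises nor lets the alkene slip into conjugation; the closest known reaction type is the stereoconvergent nickel-catalysed Negishi arylation/alkenylation of racemic acyclic α-bromo ketones, which has not been shown for a cyclic α′-bromo enone or for an α-silylated 1,1-disubstituted alkenylzinc.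

Step 3
Reactants: 8 (5R)-2-methyl-5-[1-(trimethylsilyl)ethenyl]cyclopent-2-en-1-one; 9 dichloromethane
Product: 11 (1R,5R)-1-(dichloromethyl)-2-methyl-5-[1-(trimethylsilyl)ethenyl]cyclopent-2-en-1-ol, via dichloromethyllithium 10 (not isolated)
Conditions: 9, n-BuLi, THF/Et2O, −100 °C; add 8; AcOH, −95 °C
Reagents that add atoms: none
Why: 1,2-Addition of the carbenoid LiCHCl2 to the enone carbonyl (Köbrich-type carbonyl addition) outruns enolisation at −100 °C and comes from the face opposite the C5 alkenyl group, so the new tertiary OH lies cis to that group (1R).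

Step 4
Reactants: 11 (1R,5R)-1-(dichloromethyl)-2-methyl-5-[1-(trimethylsilyl)ethenyl]cyclopent-2-en-1-ol
Product: 12 (1S,2R,3R,5S)-2-(dichloromethyl)-1-methyl-3-[1-(trimethylsilyl)ethenyl]-6-oxabicyclo[3.1.0]hexan-2-ol
Conditions: VO(acac)2 (3 mol %), t-BuOOH (1.1 equiv, decane), toluene, 0 °C
Reagents that add atoms: tert-butyl hydroperoxide, CC(C)(C)OO
Why: Hydroxy-directed vanadium-catalysed epoxidation delivers oxygen syn to the tertiary OH and therefore cis to the side chain, which sets both oxirane carbons; the allylic trisubstituted alkene reacts far faster than the hindered homoallylic vinylsilane.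

Step 5
Reactants: 12 (1S,2R,3R,5S)-2-(dichloromethyl)-1-methyl-3-[1-(trimethylsilyl)ethenyl]-6-oxabicyclo[3.1.0]hexan-2-ol
Product: 14 (1S,3R,4S,6S)-3-chloro-1-methyl-4-[1-(trimethylsilyl)ethenyl]-7-oxabicyclo[4.1.0]heptan-2-one, via lithium carbinolate 13 (not isolated)
Conditions: LiN(SiMe3)2 (1.05 equiv), THF, −78 °C, then 60 °C
Reagents that add atoms: none
Why: In this semipinacol-type one-carbon ring expansion of a lithium dichloromethylcarbinolate (Tiffeneau–Demjanov-like 1,2-shift), the oxide pushes, the allylic ring carbon (a better migrating group than the electron-poor oxirane carbon) moves with retention onto CHCl2 anti to the leaving chloride, five-to-six ring strain is released, and the rotamer with the CHCl2 hydrogen over the ring gives the axial (3R)-chloride.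

Step 6
Reactants: 14 (1S,3R,4S,6S)-3-chloro-1-methyl-4-[1-(trimethylsilyl)ethenyl]-7-oxabicyclo[4.1.0]heptan-2-one; 15 tiglic acid [(2E)-2-methylbut-2-enoic acid]
Product: 17 (1S,3S,4R,6S)-1-methyl-2-oxo-4-[1-(trimethylsilyl)ethenyl]-7-oxabicyclo[4.1.0]heptan-3-yl (2E)-2-methylbut-2-enoate, via caesium tiglate 16 (not isolated)
Conditions: 15 (1.5 equiv), Cs2CO3 (0.75 equiv), DMF, 23 °C; then 14, 23–35 °C
Reagents that add atoms: none
Why: SN2 displacement at an α-keto carbon by a soft carboxylate inverts the axial chloride to the equatorial (3S)-ester trans to the C4 group; there is no α′-hydrogen for a Favorskii path, and any equatorial chloride or axial ester epimerises to the same, more stable product.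

Step 7
Reactants: 17 (1S,3S,4R,6S)-1-methyl-2-oxo-4-[1-(trimethylsilyl)ethenyl]-7-oxabicyclo[4.1.0]heptan-3-yl (2E)-2-methylbut-2-enoate
Product: 18 (1S,3S,4R,6S)-4-(1-iodoethenyl)-1-methyl-2-oxo-7-oxabicyclo[4.1.0]heptan-3-yl (2E)-2-methylbut-2-enoate
Conditions: NIS (1.3 equiv), MeCN/ClCH2CN, 23 °C, dark
Reagents that add atoms: N-iodosuccinimide, O=C1CCC(=O)N1I
Why: Electrophilic ipso-iododesilylation of an α-silyl 1-alkene gives the 2-iodo-1-alkene under neutral conditions; the electron-poor tiglate alkene, the oxirane and the ketone are inert to NIS and no stereocentre is touched.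

Step 8
Reactants: 19 2-methylbut-3-yn-2-ol
Product: 20 (3E)-2-methyl-4-(tributylstannyl)but-3-en-2-ol
Conditions: Bu3SnH, PdCl2(PPh3)2 (1 mol %), THF, 0 °C
Reagents that add atoms: tributyltin hydride, CCCC[SnH](CCCC)CCCC
Why: Palladium-catalysed syn-hydrostannation places tin on the terminal carbon, away from the bulky carbinol, and so fixes the E geometry of the future enone.

Step 9
Reactants: 18 (1S,3S,4R,6S)-4-(1-iodoethenyl)-1-methyl-2-oxo-7-oxabicyclo[4.1.0]heptan-3-yl (2E)-2-methylbut-2-enoate; 20 (3E)-2-methyl-4-(tributylstannyl)but-3-en-2-ol; 21 carbon monoxide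
Product: 22 (1S,3S,4S,6S)-4-[(4E)-6-hydroxy-6-methyl-3-oxohepta-1,4-dien-2-yl]-1-methyl-2-oxo-7-oxabicyclo[4.1.0]heptan-3-yl (2E)-2-methylbut-2-enoate (target)
Conditions: CO (1 atm), Pd2(dba)3 (2.5 mol %), AsPh3 (20 mol %), NMP, 40 °C
Reagents that add atoms: none
Why: In this carbonylative Stille coupling, oxidative addition of the hindered vinyl iodide is followed by CO insertion faster than transmetalation, and the stannane transfers its alkenyl group with retention of E geometry under neutral conditions that spare the epoxy ketone, the ester and the free tertiary alcohol.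

## Compound list
1 | 2-methylcyclopent-2-en-1-one | CC1=CCCC1=O | starting material
2 | lithium 5-methylcyclopenta-1,4-dien-1-olate | CC1=CCC=C1[O-].[Li+] | intermediate
3 | trimethyl[(5-methylcyclopenta-1,4-dien-1-yl)oxy]silane | CC1=CCC=C1O[Si](C)(C)C | intermediate
4 | rac-5-bromo-2-methylcyclopent-2-en-1-one | CC1=CCC(Br)C1=O | intermediate
5 | (1-bromoethenyl)trimethylsilane | C=C(Br)[Si](C)(C)C | starting material
6 | [1-(trimethylsilyl)ethenyl]magnesium bromide | C=C([Mg]Br)[Si](C)(C)C | intermediate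
7 | [1-(trimethylsilyl)ethenyl]zinc chloride | C=C([Zn]Cl)[Si](C)(C)C | intermediate
8 | (5R)-2-methyl-5-[1-(trimethylsilyl)ethenyl]cyclopent-2-en-1-one | CC1=CC[C@@H](C(=C)[Si](C)(C)C)C1=O | intermediate
9 | dichloromethane | ClCCl | starting material
10 | dichloromethyllithium | [Li]C(Cl)Cl | intermediate
11 | (1R,5R)-1-(dichloromethyl)-2-methyl-5-[1-(trimethylsilyl)ethenyl]cyclopent-2-en-1-ol | CC1=CC[C@@H](C(=C)[Si](C)(C)C)[C@]1(O)C(Cl)Cl | intermediate
12 | (1S,2R,3R,5S)-2-(dichloromethyl)-1-methyl-3-[1-(trimethylsilyl)ethenyl]-6-oxabicyclo[3.1.0]hexan-2-ol | C[C@]12O[C@H]1C[C@@H](C(=C)[Si](C)(C)C)[C@]2(O)C(Cl)Cl | intermediate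
13 | lithium salt of 12 (carbinolate) | C[C@]12O[C@H]1C[C@@H](C(=C)[Si](C)(C)C)[C@]2([O-])C(Cl)Cl.[Li+] | intermediate
14 | (1S,3R,4S,6S)-3-chloro-1-methyl-4-[1-(trimethylsilyl)ethenyl]-7-oxabicyclo[4.1.0]heptan-2-one | C[C@]12O[C@H]1C[C@@H](C(=C)[Si](C)(C)C)[C@@H](Cl)C2=O | intermediate
15 | tiglic acid, (2E)-2-methylbut-2-enoic acid | C/C=C(\C)C(=O)O | starting material
16 | caesium (2E)-2-methylbut-2-enoate | C/C=C(\C)C(=O)[O-].[Cs+] | intermediate
17 | (1S,3S,4R,6S)-1-methyl-2-oxo-4-[1-(trimethylsilyl)ethenyl]-7-oxabicyclo[4.1.0]heptan-3-yl (2E)-2-methylbut-2-enoate | C[C@]12O[C@H]1C[C@@H](C(=C)[Si](C)(C)C)[C@H](OC(=O)/C(C)=C/C)C2=O | intermediate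
18 | (1S,3S,4R,6S)-4-(1-iodoethenyl)-1-methyl-2-oxo-7-oxabicyclo[4.1.0]heptan-3-yl (2E)-2-methylbut-2-enoate | C[C@]12O[C@H]1C[C@@H](C(I)=C)[C@H](OC(=O)/C(C)=C/C)C2=O | intermediate
19 | 2-methylbut-3-yn-2-ol | CC(C)(O)C#C | starting material
20 | (3E)-2-methyl-4-(tributylstannyl)but-3-en-2-ol | CC(C)(O)/C=C/[Sn](CCCC)(CCCC)CCCC | intermediate
21 | carbon monoxide | [C-]#[O+] | starting material
22 | (1S,3S,4S,6S)-4-[(4E)-6-hydroxy-6-methyl-3-oxohepta-1,4-dien-2-yl]-1-methyl-2-oxo-7-oxabicyclo[4.1.0]heptan-3-yl (2E)-2-methylbut-2-enoate | C=C(C(=O)/C=C/C(C)(C)O)[C@@H]1C[C@@H]2O[C@]2(C)C(=O)[C@H]1OC(=O)/C(C)=C/C | target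

## Step count and risks
Total steps: 9. Longest linear sequence: 8 (steps 1–7 and 9, from 1).

**Step 2 (the proposed new coupling).**
- Possible failures are reduction or dimerisation of 4, loss of HBr to a cyclopentadienone dimer, nickel-catalysed 1,4-addition, and low ee with the bulky α-silylalkenylzinc.
- The fallback sets out from 1 and 5 and returns at 8.
- The lithium enolate of 1 [LiN(SiMe3)2] is coupled with 5 by palladium-catalysed ketone α-alkenylation [Pd2(dba)3, P(t-Bu)3, toluene]. This gives racemic 2-methyl-5-[1-(trimethylsilyl)ethenyl]cyclopent-2-en-1-one F1.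
- NaBH4/CeCl3·7H2O in MeOH reduces F1 from the face opposite the side chain to racemic cis-2-methyl-5-[1-(trimethylsilyl)ethenyl]cyclopent-2-en-1-ol F2.
- Candida antarctica lipase B with vinyl acetate acetylates the unwanted antipode to (1S,5S)-2-methyl-5-[1-(trimethylsilyl)ethenyl]cyclopent-2-en-1-yl acetate F3.
- The resolution leaves (1R,5R)-2-methyl-5-[1-(trimethylsilyl)ethenyl]cyclopent-2-en-1-ol F4, which Dess–Martin periodinane oxidises to 8 without touching the α-centre.

**Step 5 (ring expansion).**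
- The carbinolate may close to a chloro-oxirane and collapse to an α-chloro aldehyde.
- The oxirane carbon may migrate instead of the allylic carbon.
- The oxide, which lies cis to the vinylsilane, may take the silyl group in a 1,4 carbon-to-oxygen shift. Lithium in THF is chosen to suppress this.
- Proton transfer to the acidic product may slow conversion.
- The fallback sets out from 12 and returns at 17, bypassing 14.
- Aqueous K2CO3 in 2-propanol hydrolyses the dichloromethyl group to (1S,2R,3R,5S)-2-hydroxy-1-methyl-3-[1-(trimethylsilyl)ethenyl]-6-oxabicyclo[3.1.0]hexane-2-carbaldehyde F5.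
- An α-ketol (acyloin) rearrangement under equilibrating conditions (catalytic KOt-Bu, THF, 0 °C) moves the same ring carbon onto the formyl carbon. It gives the diequatorial ketol (1S,3S,4R,6S)-3-hydroxy-1-methyl-4-[1-(trimethylsilyl)ethenyl]-7-oxabicyclo[4.1.0]heptan-2-one F6.
- Yamaguchi esterification of F6 with 15 (2,4,6-trichlorobenzoyl chloride, Et3N, DMAP) gives 17.

**Step 9 (carbonylative coupling).**
- Direct coupling without CO uptake, slow oxidative addition of the hindered iodide, and Michael addition or polymerisation of the dienone can all erode the yield on the most valuable material.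
- The fallback sets out from 18 and returns at 22. It separates CO uptake from the C–C coupling.
- Hydroxycarbonylation [Pd(OAc)2, PPh3, CO, H2O, Et3N, DMF, 23 °C] gives 2-[(1S,3S,4S,6S)-1-methyl-3-{[(2E)-2-methylbut-2-enoyl]oxy}-2-oxo-7-oxabicyclo[4.1.0]heptan-4-yl]prop-2-enoic acid F7.
- 1-Chloro-N,N,2-trimethylprop-1-en-1-amine converts F7 under neutral conditions into the corresponding prop-2-enoyl chloride F8.
- A CO-free Stille acylation of F8 with 20 [Pd2(dba)3, P(2-furyl)3, THF, 23 °C] gives 22.

## Further compounds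
F1 | step 2 | rac-2-methyl-5-[1-(trimethylsilyl)ethenyl]cyclopent-2-en-1-one | CC1=CC[C@@H](C(=C)[Si](C)(C)C)C1=O.CC1=CC[C@H](C(=C)[Si](C)(C)C)C1=O
F2 | step 2 | rac-cis-2-methyl-5-[1-(trimethylsilyl)ethenyl]cyclopent-2-en-1-ol | CC1=CC[C@@H](C(=C)[Si](C)(C)C)[C@H]1O.CC1=CC[C@H](C(=C)[Si](C)(C)C)[C@@H]1O
F3 | step 2 | (1S,5S)-2-methyl-5-[1-(trimethylsilyl)ethenyl]cyclopent-2-en-1-yl acetate | CC1=CC[C@H](C(=C)[Si](C)(C)C)[C@@H]1OC(C)=O
F4 | step 2 | (1R,5R)-2-methyl-5-[1-(trimethylsilyl)ethenyl]cyclopent-2-en-1-ol | CC1=CC[C@@H](C(=C)[Si](C)(C)C)[C@H]1O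
F5 | step 5 | (1S,2R,3R,5S)-2-hydroxy-1-methyl-3-[1-(trimethylsilyl)ethenyl]-6-oxabicyclo[3.1.0]hexane-2-carbaldehyde | C[C@]12O[C@H]1C[C@@H](C(=C)[Si](C)(C)C)[C@]2(O)C=O
F6 | step 5 | (1S,3S,4R,6S)-3-hydroxy-1-methyl-4-[1-(trimethylsilyl)ethenyl]-7-oxabicyclo[4.1.0]heptan-2-one | C[C@]12O[C@H]1C[C@@H](C(=C)[Si](C)(C)C)[C@H](O)C2=O
F7 | step 9 | 2-[(1S,3S,4S,6S)-1-methyl-3-{[(2E)-2-methylbut-2-enoyl]oxy}-2-oxo-7-oxabicyclo[4.1.0]heptan-4-yl]prop-2-enoic acid | C[C@]12O[C@H]1C[C@@H](C(=C)C(=O)O)[C@H](OC(=O)/C(C)=C/C)C2=O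
F8 | step 9 | 2-[(1S,3S,4S,6S)-1-methyl-3-{[(2E)-2-methylbut-2-enoyl]oxy}-2-oxo-7-oxabicyclo[4.1.0]heptan-4-yl]prop-2-enoyl chloride | C[C@]12O[C@H]1C[C@@H](C(=C)C(=O)Cl)[C@H](OC(=O)/C(C)=C/C)C2=O
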